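The winter run ended with substrate down to 0.1% but only 54.0% as target, so 46.0% of the charge went some other way, and the midnight run hints at which way.

| flask | substrate | coupling partner | temperature | remark | time |
|---|---|---|---|---|---|
| winter | 0.37 mM | 0.70 mM | 58 °C | run made earlier |  |
| dawn | 1.3 mM | 0.70 mM | 74 °C | run made earlier |  |
| midnight | 2.1 mM | 0.70 mM | 58 °C | run made earlier |  |
| noon | 1 mM | 0.67 mM | 74 °C | run made earlier |  |
| birch | 0.60 mM | 2.00 mM | 50 °C |  | 4.0 min |
| larch | 3.0 mM | 0.250 mM | 80 °C |  | 4.0 min |
| alder | 3.0 mM | 0.700 mM | 80 °C |  | 4.0 min |
| maple | 0.50 mM | 0.700 mM | 50 °C |  | 4.0 min |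
| cedar | 1.0 mM | 0.700 mM | 50 °C |  | 4.0 min |

- winter (time / min: target / %, substrate / %): 0.500: 54.6, 0; 1.00: 54.6, 0.4; 1.50: 54.1, 0.4; 2.50: 54.2, 0.2; 3.00: 54.0, 0.1
- dawn (time / s: target / %, substrate / %): 10.0: 33.1, 26.1; 15.0: 34.1, 23.9; 25.0: 33.5, 20.0; 60.0: 34.0, 10.8
- midnight (time / min: target / %, substrate / %): 0.500: 16.8, 33.0; 1.00: 16.4, 29.0; 1.50: 16.5, 24.8; 2.50: 16.6, 18.9; 3.00: 16.3, 16.5
- noon (time / s: target / %, substrate / %): 10.0: 44.1, 18.6; 12.0: 43.9, 17.6; 25.0: 43.5, 14.4; 40.0: 43.7, 10.8; 60.0: 43.6, 7.2

(each reading ± 0.3 percentage points)

- the earlier runs were read with a standard deviation of 0.3 percentage points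

- ranking by amount of target, in percent of the substrate charged, from high to low, at 4.0 min (birch / larch / alder / maple / cedar)
- the amount of target, in percent of the substrate charged of the flask you put first, at 4.0 min
- the amount of target, in percent of the substrate charged of the flask you put last, at 4.0 min

Why does target stop in the midnight run? It stays near 16.3% while substrate falls from 33.0% to 16.5%, so substrate is not what it lacks. The other charged thing is the coupling partner.

Does all the partner become target? No. Counting one partner per target, that target accounts for 48.9% of the partner charged, so a second path seems to consume partner as well.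

What do you assume about that path? This is my own guess: the loss speeds up with the partner level and the target path doesn't, so at any moment loss over target is proportional to the partner level.

Winter gives the number. Loss over target is 0.852 at a mean partner level of 0.515 mM, which gives 1.65 mM⁻¹. Call this g, the partner penalty, a selectivity factor: loss per unit of target per unit of partner level.

And integrated? I count one partner for each target and each loss. So the fraction of substrate becoming target is the natural log of (one plus g times partner charged) over (one plus g times partner left), divided by g times substrate charged. Partner left is charge minus substrate, or nothing where substrate is the larger charge. Carrying g unchanged across temperatures, maple gets 58.4% and birch 26.4%, less than maple despite its larger partner charge.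

Where does this break? Midnight itself: the rule gives 22.1% against a reading of 16.3%. So I shade the flasks with substrate in excess by that ratio, 0.736: cedar 34.2%, alder 11.4%, larch 5.13%. My order is therefore maple, cedar, birch, alder, larch.

The forecast gives birch > maple > cedar > alder > larch, with 50% first and 4.3% last, placing birch at the head “assuming partner helps”.

The flasks give maple > cedar > birch > alder > larch, with 51.7% first and 4.92% last.

    intermediate A → intermediate B (k = 0.00443 s⁻¹, Ea = 97.0 kJ mol⁻¹)
    coupling partner + intermediate A → target (k = 1620 M⁻¹ s⁻¹, Ea = 46.0 kJ mol⁻¹)
    intermediate B ⇌ intermediate C (K = 0.443, k = 0.547 s⁻¹, Ea = 83.0 kJ mol⁻¹, ΔH = 2.00 kJ mol⁻¹)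
    substrate + coupling partner → side product (k = 183 M⁻¹ s⁻¹, Ea = 39.0 kJ mol⁻¹)
    substrate ⇌ intermediate A (K = 1.00, k = 0.103 s⁻¹, Ea = 72.0 kJ mol⁻¹, ΔH = −26.0 kJ mol⁻¹)
    (constants at 50 °C)

The level to watch is the partner's. Birch holds 24.2% of target with 70.0% of its partner charge still left. In maple, the falling partner level is part of why target reaches 51.7% rather than the 42.3% it reaches with partner held at its charge. At that held level, g gives 46.3%. In larch, the falling partner level is the main reason target reaches 4.92% rather than the 70.1% it reaches with partner held at its charge. At that held level, g gives 70.7%.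

The runs were computed with constants of no real substance; noise was put on by code.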